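**Retrosynthetic overview**
1. Feature: in the 2,4-dihydroxy-3-methoxyphenyl ring (C1 carries the chain, C2 OH, C3 OMe, C4 OH, C5 and C6 H) the O–C2–C3(OMe)–C4–O triad is the enol form of a 4-alkyl-2-methoxycyclohexane-1,3-dione, two hydrogens (at C5 and C6) below the arene; the 4-methoxyphenyl ring is bought.
2. Endgame, backwards: chain ketone from its dioxolane; arene from the dione by palladium-catalysed dehydrogenation; dione from a C1 benzyl ester by hydrogenolysis and decarboxylation.
3. Key disconnection: C3–C4, a Dieckmann closure of the methoxymethyl ketone enolate (C3) onto the propanoate ester carbonyl (C4) of a keto diester whose C1 is quaternary.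
4. The keto diester comes from benzyl 4-methoxyacetoacetate by C-alkylation with the chain iodo ketal and Michael addition to methyl acrylate; the iodo ketal comes from 5-(4-methoxyphenyl)pentanoic acid via Weinreb amide, vinyl ketone and Me3SiI/ethylene glycol.
5. Ring order: the six-membered carbocycle is the only ring made (step 7); it is aromatized in step 9.

Key step: step 7

Remark: the cyclohexane-1,3-diones are drawn as diketones although they should exist largely as enols. The target is achiral and is taken in the open keto-phenol form drawn; a cyclic hemiketal with the C2 hydroxyl may be present in equilibrium.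

**Route**

Step 1
Reactants: 1 5-(4-methoxyphenyl)pentanoic acid
Product: 3 N-methoxy-N-methyl-5-(4-methoxyphenyl)pentanamide, via acyl imidazolide 2 (not isolated)
Conditions: CDI (1.1 equiv), CH2Cl2, rt; then MeNHOMe·HCl (1.2 equiv), rt
Reagents that add atoms: N,O-dimethylhydroxylamine hydrochloride, CNOC.Cl; 1,1'-carbonyldiimidazole, O=C(n1ccnc1)n1ccnc1 (its imidazolyl group stays only in intermediate 2)
Why: Amide formation through the acyl imidazolide is a standard Weinreb amide synthesis and touches neither the aryl ether nor any stereocentre.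

Step 2
Reactants: 3 N-methoxy-N-methyl-5-(4-methoxyphenyl)pentanamide; 4 vinylmagnesium bromide
Product: 5 7-(4-methoxyphenyl)hept-1-en-3-one
Conditions: CH2=CHMgBr (1.3 equiv), THF, −10 °C → 0 °C; inverse quench into 2 M HCl, 0 °C
Reagents that add atoms: none
Why: Weinreb ketone synthesis, in which the magnesium chelate of the tetrahedral adduct prevents a second addition and the inverse acid quench protonates the released N,O-dimethylhydroxylamine before it can add to the vinyl ketone.

Step 3
Reactants: 5 7-(4-methoxyphenyl)hept-1-en-3-one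
Product: 7 2-(2-iodoethyl)-2-[4-(4-methoxyphenyl)butyl]-1,3-dioxolane, via iodo silyl enol ether 6 (not isolated)
Conditions: Me3SiI (1.2 equiv), CH2Cl2, −78 °C → −40 °C; then HOCH2CH2OH (2 equiv), −40 °C → rt
Reagents that add atoms: iodotrimethylsilane, C[Si](C)(C)I; ethylene glycol, OCCO
Why: Conjugate addition of iodotrimethylsilane to the vinyl ketone gives the β-iodo silyl enol ether (Z expected, of no consequence), which ethylene glycol converts into the dioxolane under the hydrogen iodide formed (hydroiodination–ketalization of an enone), the low temperature and short contact sparing the aryl methyl ether.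

Step 4
Reactants: 8 methyl 4-methoxyacetoacetate
Product: 9 benzyl 4-methoxy-3-oxobutanoate
Conditions: BnOH (0.9 equiv), DMAP (0.1 equiv), toluene, reflux, MeOH distilled off
Reagents that add atoms: benzyl alcohol, OCc1ccccc1
Why: Transesterification of a β-keto ester (acylketene or DMAP acyl transfer) driven by removal of methanol, chosen so that the temporary ester can later be removed by hydrogenolysis without heat, acid or halide, all of which would endanger the dioxolane next to an acidic dione.

Step 5
Reactants: 9 benzyl 4-methoxy-3-oxobutanoate; 7 2-(2-iodoethyl)-2-[4-(4-methoxyphenyl)butyl]-1,3-dioxolane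
Product: 10 benzyl 2-(methoxyacetyl)-4-{2-[4-(4-methoxyphenyl)butyl]-1,3-dioxolan-2-yl}butanoate (racemic)
Conditions: 9 (1.5 equiv), NaH (1.4 equiv), THF–DMF, 0 °C; then 7 (1.0 equiv), 50 °C
Reagents that add atoms: none
Why: Acetoacetic ester alkylation, an SN2 C-alkylation of the sodium enolate at the doubly activated C2 by a primary iodide, with excess keto ester suppressing dialkylation; the new stereocentre is racemic and is destroyed later.

Step 6
Reactants: 10 benzyl 2-(methoxyacetyl)-4-{2-[4-(4-methoxyphenyl)butyl]-1,3-dioxolan-2-yl}butanoate; 11 methyl acrylate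
Product: 12 1-benzyl 5-methyl 2-(methoxyacetyl)-2-{2-[2-[4-(4-methoxyphenyl)butyl]-1,3-dioxolan-2-yl]ethyl}pentanedioate (racemic)
Conditions: methyl acrylate (1.5 equiv), DBU (0.2 equiv), MeCN, rt
Reagents that add atoms: none
Why: Base-catalysed Michael addition of the tertiary β-keto ester carbon to methyl acrylate builds the quaternary carbon (future ring C1, racemic, lost again on decarboxylation and aromatization), the weak catalytic base being too mild for Claisen or aldol chemistry.

Step 7
Reactants: 12 1-benzyl 5-methyl 2-(methoxyacetyl)-2-{2-[2-[4-(4-methoxyphenyl)butyl]-1,3-dioxolan-2-yl]ethyl}pentanedioate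
Product: 13 benzyl 3-methoxy-1-{2-[2-[4-(4-methoxyphenyl)butyl]-1,3-dioxolan-2-yl]ethyl}-2,4-dioxocyclohexane-1-carboxylate (racemic)
Conditions: KOtBu (1.5 equiv), THF, −20 °C → rt; then 1 M HCl to pH 4, 0 °C
Reagents that add atoms: none
Why: tert-Butoxide removes a proton from the methoxy-bearing CH2 of the methoxyacetyl group, the only α-position of the ketone because C1 is quaternary, and the enolate carbon (future C3) adds to the methyl ester carbonyl of the propanoate arm (future C4), the tetrahedral intermediate expelling methoxide to form the C3–C4 bond. The closest known reaction type is the Dieckmann (intramolecular Claisen) cyclization of 5-oxohexanoates to cyclohexane-1,3-diones. The ring closes in a 6-(enolexo)-exo-trig mode through C3, the ketone carbon C2, C1, the methylene carbons C6 and C5 and the ester carbon C4. C1 was made racemic in step 6 and C3 is enolised in the product, so no stereocentre needs control and both disappear by step 9. The step needs enolisation at C3 in preference to the ester α-methylene and six-ring closure in preference to every other mode: the ketone α-hydrogens are markedly more acidic than those of the ester, each alternative Claisen or aldol closure (onto the benzyl ester or from the ester enolate) would give a four-membered ring, and enol-lactone formation by O-acylation is reversible. Retro-Claisen and retro-Michael cleavage of the non-enolisable β-keto ester should be held back by the bulky, weakly nucleophilic base at low temperature and by immediate deprotonation of the 2-methoxy-1,3-dione between its carbonyls, which makes the closure irreversible.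

Step 8
Reactants: 13 benzyl 3-methoxy-1-{2-[2-[4-(4-methoxyphenyl)butyl]-1,3-dioxolan-2-yl]ethyl}-2,4-dioxocyclohexane-1-carboxylate
Product: 15 2-methoxy-4-{2-[2-[4-(4-methoxyphenyl)butyl]-1,3-dioxolan-2-yl]ethyl}cyclohexane-1,3-dione (racemic), via dioxo acid 14 (not isolated)
Conditions: H2 (1 atm), Pd/C (10 wt%), EtOAc, rt; then 45 °C
Reagents that add atoms: none
Why: Hydrogenolysis of the benzyl ester gives the β-keto acid, which should lose carbon dioxide through the cyclic enol transition state on gentle warming (debenzylative decarboxylation), the neutral anhydrous medium leaving the dioxolane, the anisole ring and the enol double bond untouched; the remaining ring stereocentres are epimerizable and vanish on aromatization.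

Step 9
Reactants: 15 2-methoxy-4-{2-[2-[4-(4-methoxyphenyl)butyl]-1,3-dioxolan-2-yl]ethyl}cyclohexane-1,3-dione
Product: 16 2-methoxy-4-{2-[2-[4-(4-methoxyphenyl)butyl]-1,3-dioxolan-2-yl]ethyl}benzene-1,3-diol
Conditions: Pd/C (10 wt%, 5 mol% Pd), K2CO3 (0.2 equiv), DMA, 150 °C, N2 sweep
Reagents that add atoms: none
Why: Heterogeneous palladium-catalysed dehydrogenation of a cyclohexane-1,3-dione to a resorcinol, in which the enolised dione (a 3-hydroxycyclohexenone) loses the hydrogens at C5 and C6 on the metal and the resulting dienone tautomerizes irreversibly to the arene, the substituent pattern (chain C1, OH C2, OMe C3, OH C4) being fixed by the ring construction and the carbonate keeping the medium non-acidic for the dioxolane.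

Step 10
Reactants: 16 2-methoxy-4-{2-[2-[4-(4-methoxyphenyl)butyl]-1,3-dioxolan-2-yl]ethyl}benzene-1,3-diol
Product: 17 1-(2,4-dihydroxy-3-methoxyphenyl)-7-(4-methoxyphenyl)heptan-3-one
Conditions: 1 M HCl, THF, rt
Reagents that add atoms: water, O
Why: Acid-catalysed hydrolysis of the dioxolane (ketal deprotection) frees the chain ketone, water as the only nucleophile avoiding mixed ketals with the neighbouring phenol, and no stereocentre is present.

**Compound list**
1 | 5-(4-methoxyphenyl)pentanoic acid | COc1ccc(CCCCC(=O)O)cc1 | starting material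
2 | 1-[5-(4-methoxyphenyl)pentanoyl]imidazole (acyl imidazolide, not isolated) | COc1ccc(CCCCC(=O)n2ccnc2)cc1 | intermediate
3 | N-methoxy-N-methyl-5-(4-methoxyphenyl)pentanamide | COc1ccc(CCCCC(=O)N(C)OC)cc1 | intermediate
4 | vinylmagnesium bromide | C=C[Mg]Br | starting material
5 | 7-(4-methoxyphenyl)hept-1-en-3-one | COc1ccc(CCCCC(=O)C=C)cc1 | intermediate
6 | {[(2Z)-1-iodo-7-(4-methoxyphenyl)hept-2-en-3-yl]oxy}trimethylsilane (not isolated) | COc1ccc(CCCC/C(O[Si](C)(C)C)=C/CI)cc1 | intermediate
7 | 2-(2-iodoethyl)-2-[4-(4-methoxyphenyl)butyl]-1,3-dioxolane | COc1ccc(CCCCC2(CCI)OCCO2)cc1 | intermediate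
8 | methyl 4-methoxyacetoacetate (methyl 4-methoxy-3-oxobutanoate) | COCC(=O)CC(=O)OC | starting material
9 | benzyl 4-methoxy-3-oxobutanoate | COCC(=O)CC(=O)OCc1ccccc1 | intermediate
10 | benzyl 2-(methoxyacetyl)-4-{2-[4-(4-methoxyphenyl)butyl]-1,3-dioxolan-2-yl}butanoate (racemic) | COCC(=O)C(CCC1(CCCCc2ccc(OC)cc2)OCCO1)C(=O)OCc1ccccc1 | intermediate
11 | methyl acrylate | C=CC(=O)OC | starting material
12 | 1-benzyl 5-methyl 2-(methoxyacetyl)-2-{2-[2-[4-(4-methoxyphenyl)butyl]-1,3-dioxolan-2-yl]ethyl}pentanedioate (racemic) | COCC(=O)C(CCC(=O)OC)(CCC1(CCCCc2ccc(OC)cc2)OCCO1)C(=O)OCc1ccccc1 | intermediate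
13 | benzyl 3-methoxy-1-{2-[2-[4-(4-methoxyphenyl)butyl]-1,3-dioxolan-2-yl]ethyl}-2,4-dioxocyclohexane-1-carboxylate (racemic at C1, C3 enolised) | COC1C(=O)CCC(CCC2(CCCCc3ccc(OC)cc3)OCCO2)(C(=O)OCc4ccccc4)C1=O | intermediate
14 | 3-methoxy-1-{2-[2-[4-(4-methoxyphenyl)butyl]-1,3-dioxolan-2-yl]ethyl}-2,4-dioxocyclohexane-1-carboxylic acid (racemic, not isolated) | COC1C(=O)CCC(CCC2(CCCCc3ccc(OC)cc3)OCCO2)(C(=O)O)C1=O | intermediate
15 | 2-methoxy-4-{2-[2-[4-(4-methoxyphenyl)butyl]-1,3-dioxolan-2-yl]ethyl}cyclohexane-1,3-dione (racemic, enolised) | COC1C(=O)CCC(CCC2(CCCCc3ccc(OC)cc3)OCCO2)C1=O | intermediate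
16 | 2-methoxy-4-{2-[2-[4-(4-methoxyphenyl)butyl]-1,3-dioxolan-2-yl]ethyl}benzene-1,3-diol | COc1ccc(CCCCC2(CCc3ccc(O)c(OC)c3O)OCCO2)cc1 | intermediate
17 | 1-(2,4-dihydroxy-3-methoxyphenyl)-7-(4-methoxyphenyl)heptan-3-one (achiral) | COc1ccc(CCCCC(=O)CCc2ccc(O)c(OC)c2O)cc1 | target

**Step count**
Total: 10 steps. Longest linear sequence: 9 steps (steps 1, 2, 3, 5, 6, 7, 8, 9, 10; step 4 is a one-step side branch).

**Steps most likely to fail**

Step 7. Alkoxide attack at the ketone of the non-enolisable β-keto ester (retro-Claisen loss of the methoxyacetyl group) or retro-Michael loss of acrylate may outrun ring closure. The fallback removes the temporary ester before cyclization. It sets out from 12: hydrogenolysis (H2, Pd/C, EtOAc, rt) should give 5-methoxy-2-(methoxyacetyl)-2-{2-[2-[4-(4-methoxyphenyl)butyl]-1,3-dioxolan-2-yl]ethyl}-5-oxopentanoic acid F1, which decarboxylates on warming to methyl 6-methoxy-4-{2-[2-[4-(4-methoxyphenyl)butyl]-1,3-dioxolan-2-yl]ethyl}-5-oxohexanoate F2. F2 is a plain 5-oxohexanoate with no β-keto ester left to cleave. Its Dieckmann closure (KOtBu, THF, 0 °C) forms the same C3–C4 bond, since enolisation on the other side of the ketone can lead only to a four-membered ring. The fallback comes back to the route at 15.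

Step 9. Turnover may stall because the dione binds palladium as a chelating enolate, the hydrogen released may cause hydrogenolytic loss of a ring oxygen, or the dioxolane may exchange thermally with the enol. The fallback replaces catalytic dehydrogenation by quinone oxidation of a silyl dienol ether and sets out from 15. Double deprotonation (LiN(iPr)2, 2.2 equiv, THF, −78 °C) and O-silylation with Me3SiCl should give 2-methoxy-6-{2-[2-[4-(4-methoxyphenyl)butyl]-1,3-dioxolan-2-yl]ethyl}-1,3-bis(trimethylsilyloxy)cyclohexa-1,3-diene F3. DDQ (2,6-lutidine, CH2Cl2, 0 °C) should aromatize this cyclohexa-1,3-diene to 2-methoxy-4-{2-[2-[4-(4-methoxyphenyl)butyl]-1,3-dioxolan-2-yl]ethyl}-1,3-bis(trimethylsilyloxy)benzene F4. The aqueous HCl/THF of step 10 then cleaves both silyl ethers and the dioxolane, so the fallback comes back at 17.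

Step 5. Elimination of hydrogen iodide from the β-iodo ketal by the basic enolate, or O-alkylation, may consume the iodide. The fallback replaces the alkylation by conjugate addition and sets out from 9 and 5. Michael addition of 9 to the vinyl ketone 5 (K2CO3 cat., acetone, rt) should give benzyl 2-(methoxyacetyl)-9-(4-methoxyphenyl)-5-oxononanoate F5. A second Michael addition to methyl acrylate 11 (DBU cat., MeCN, rt) should give 1-benzyl 5-methyl 2-(methoxyacetyl)-2-[7-(4-methoxyphenyl)-3-oxoheptyl]pentanedioate F6. Chemoselective ketalization of the unhindered chain ketone (Me3SiOCH2CH2OSiMe3, Me3SiOTf cat., CH2Cl2, −78 °C) should leave the methoxyacetyl ketone alone, since it sits on a quaternary carbon and is deactivated by its α-alkoxy group. The fallback comes back at 12.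

**Further compounds**
F1 | step 7 | 5-methoxy-2-(methoxyacetyl)-2-{2-[2-[4-(4-methoxyphenyl)butyl]-1,3-dioxolan-2-yl]ethyl}-5-oxopentanoic acid (racemic) | COCC(=O)C(CCC(=O)OC)(CCC1(CCCCc2ccc(OC)cc2)OCCO1)C(=O)O
F2 | step 7 | methyl 6-methoxy-4-{2-[2-[4-(4-methoxyphenyl)butyl]-1,3-dioxolan-2-yl]ethyl}-5-oxohexanoate (racemic) | COCC(=O)C(CCC(=O)OC)CCC1(CCCCc2ccc(OC)cc2)OCCO1
F3 | step 9 | 2-methoxy-6-{2-[2-[4-(4-methoxyphenyl)butyl]-1,3-dioxolan-2-yl]ethyl}-1,3-bis(trimethylsilyloxy)cyclohexa-1,3-diene (racemic) | COC1=C(O[Si](C)(C)C)C(CCC2(CCCCc3ccc(OC)cc3)OCCO2)CC=C1O[Si](C)(C)C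
F4 | step 9 | 2-methoxy-4-{2-[2-[4-(4-methoxyphenyl)butyl]-1,3-dioxolan-2-yl]ethyl}-1,3-bis(trimethylsilyloxy)benzene | COc1ccc(CCCCC2(CCc3ccc(O[Si](C)(C)C)c(OC)c3O[Si](C)(C)C)OCCO2)cc1
F5 | step 5 | benzyl 2-(methoxyacetyl)-9-(4-methoxyphenyl)-5-oxononanoate (racemic) | COCC(=O)C(CCC(=O)CCCCc1ccc(OC)cc1)C(=O)OCc1ccccc1
F6 | step 5 | 1-benzyl 5-methyl 2-(methoxyacetyl)-2-[7-(4-methoxyphenyl)-3-oxoheptyl]pentanedioate (racemic) | COCC(=O)C(CCC(=O)OC)(CCC(=O)CCCCc1ccc(OC)cc1)C(=O)OCc1ccccc1
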